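One unit serves these books: the equivalent, X charged per Z charged, so that every entry is a fraction of the Z charge.

common to all: Z 0.25 M

| flask | X | remark | time |
|---|---|---|---|
| Tuesday's | 0.075 M | run made earlier |  |
| Saturday's | 0.74 M | run made earlier |  |
| violet | 0.200 M |  | 12 min |
| blue | 0.125 M |  | 12 min |
| green | 1.00 M |  | 12 min |

| run | time / min | G / % | J / % | Z / % |
|---|---|---|---|---|
| Tuesday's | 2.00 | 1.8 | 8.5 | 74.2 |
| Tuesday's | 4.00 | 2.4 | 6.1 | 74.4 |
| Tuesday's | 6.00 | 1.2 | 4.3 | 75.4 |
| Tuesday's | 8.00 | 3.0 | 4.4 | 75.0 |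
| Tuesday's | 10.0 | 2.0 | 2.8 | 74.6 |
| Tuesday's | 12.0 | 2.2 | 2.9 | 75.1 |
| Saturday's | 2.00 | 88.4 | 0.3 | 0.5 |
| Saturday's | 4.00 | 88.8 | 0 | 0.3 |
| Saturday's | 6.00 | 88.4 | 0 | 0 |
| Saturday's | 8.00 | 88.3 | 0 | 0 |
| Saturday's | 10.0 | 88.4 | 0 | 0 |
| Saturday's | 12.0 | 88.8 | 1.7 | 0 |

(readings scatter by 0.5 percentage points)

- on the list of suspects stand: Z + X -> J + L; X + J -> G + L; J + L -> Q; X -> D; J <-> E

- which of these holds the largest part of the Z at the end of violet (J / Z / G)
- which of these holds the largest part of the Z at the end of blue (J / Z / G)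
- which of these holds the largest part of the Z at the end of green (J / Z / G)
- how much G is there at the end of green, in percent of the Z charged

1. The accounts. Of the suspects, three debit X: Z + X gives J + L, X + J gives G + L, and X gives D. So each Z turned costs one equivalent, each G one more, and D takes the balance. J + L giving Q and J going to E cost no X.

2. Tuesday's run. With 0.300 equivalents, X is the limiting reagent. Z freezes early, reading 74.2 % at 2.00 min and 75.1 % at 12.0 min, a drift near the scatter of 0.5 percentage points. We book the X charge as closed. Z turned plus G, 2.2 %, comes to 27.1 % of the Z charge. The remainder gives the leak share 9.67 %, the part of the X charge booked to D while Z remains. It is a reading and carries the scatter.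

3. Violet and blue. We hold the leak share, so usable X is 0.723 equivalents in violet and 0.452 in blue. Since Z turned plus G equals usable X, Z left exceeds G by one less usable X: 27.7 % in violet and 54.8 % in blue. J ended Tuesday's run at 11.6 % of the Z turned, which puts it below Z in violet and blue, so we say Z for both.

4. Green. Usable X, 3.61 equivalents, covers both steps, so G is what Q leaves. Saturday's run at 2.96 equivalents left a gap of 11.6 %. Shrinking that gap in proportion to X gives us G of 91.4 %.

The forecast says Z, Z, G and G of 92 % (89 % to 95 %), a little above ours, on the ground that “Green has more X, so it intercepts J better”.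

The flask gives Z in violet, 41.1 % with G 12.1 %; Z in blue, 60.1 % with G 4.89 %; and G in green, 95.3 %.

    Z + X → J + L (k = 3.70 L mol⁻¹ s⁻¹)
    X + J → G + L (k = 2.10 L mol⁻¹ s⁻¹)
    J + L → Q (k = 0.110 L mol⁻¹ s⁻¹)
    X → D (k = 0.0940 s⁻¹)
    J ⇌ E (K = 1.00, k = 0.160 s⁻¹)

Z less G is 29.0 % in violet and 55.2 % in blue, against our booked 27.7 % and 54.8 %. Green's G stands 3.9 points above our figure. A neighbour of green has 0.40 M of X, so 1.60 equivalents and 1.45 usable. Its Z left is 8.5 %, so the books give G of 53.0 %; the flask holds 43.5 %. Its D is 0.0626 M, which is 15.7 % of its X charge.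

The data stem from a simulated flask on assumed constants; scatter was added.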